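**Retrosynthetic overview**

1. Labdane numbering is used (decalin C1–C10; C17 on C8, C18/C19 on C4, C20 on C10, side chain C11–C16 on C9; α = face opposite C20). The target is 3α,6β,19-trihydroxylabda-8,13E-dien-15-oic acid.
2. Enabling feature: ring B is a cyclohexene (C5–C6–C7–C8=C9–C10) whose tetrasubstituted C8=C9 bond lies opposite the C5–C6 bond, with C6 oxygenated and C5–C10 shared with ring A. This is the retron of a [4+2] addition of a C5=C6 dienophile to a C7=C8–C9=C10 diene joined through C1–C4.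
3. Key disconnection: C6–C7 together with C5–C10, by intramolecular Diels–Alder reaction of an acyclic (E)-nitroalkene (nitro on C6 as latent C6 oxygen). Rings A and B form in the same step; then C6–NO2 → C6=O → 6β-OH.
4. Diene: the C9=C10 geometry comes from a (Z)-enol triflate of a β-keto ester (C8–C9–C10) and stereoretentive methylation (C20). The C8 ester becomes the isopropenyl group (C17, C7). C11–C14 enter by alkylation at C9, and C15/C16 by late methylalumination–acylation of the alkyne.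
5. Tether: C3/C4 come from an iridium-catalysed tert-(hydroxy)prenylation of methyl 4-oxobutanoate (C10, C1–C3) with isoprene monoxide. The vinyl group becomes C19 (acetal, then the small axial CHO that steers the cycloaddition), CH2OH becomes C5, and nitromethane supplies C6.

Key step: step 14

Remark (assumption on step 1): the anti selectivity of the tert-(hydroxy)prenylation is taken to mean that the secondary hydroxyl and the CH2OH group are anti when the chain is drawn as a zigzag through the vinyl group; this is the (R,R) relationship of 4, from which the vinyl group becomes C19 and CH2OH becomes C5.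

**Route**

Step 1
Reactants: 1 methyl 4-oxobutanoate; 2 isoprene monoxide (2-methyl-2-vinyloxirane, racemic)
Product: 4 (5R)-5-[(2R)-1-hydroxy-2-methylbut-3-en-2-yl]oxolan-2-one, via hydroxy ester 3 (not isolated)
Conditions: [Ir(cod)Cl]2 (2.5 mol%), Tol-BINAP (5 mol%, the enantiomer that gives the (R)-carbinol), 4-cyano-3-nitrobenzoic acid (10 mol%), K3PO4 (5 mol%), i-PrOH (2 equiv), THF, 60 °C; then TsOH (cat.), CH2Cl2, rt
Reagents that add atoms: none
Why: Iridium-catalysed transfer-hydrogenative carbonyl allylation (tert-(hydroxy)prenylation) through a closed chair-like transition state of the (E)-σ-allyliridium species should set C3 (R) and the quaternary C4 (R) in the anti sense under control of the chiral bisphosphine, and the γ-hydroxy ester then lactonises.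

Step 2
Reactants: 4 (5R)-5-[(2R)-1-hydroxy-2-methylbut-3-en-2-yl]oxolan-2-one
Product: 6 (5R)-5-[(2R)-1-hydroxy-3,3-dimethoxy-2-methylpropan-2-yl]oxolan-2-one, via aldehyde 5 (not isolated)
Conditions: O3, CH2Cl2/MeOH, −78 °C; Me2S; then HC(OMe)3, TsOH (cat.), MeOH, rt
Reagents that add atoms: ozone, [O-][O+]=O (carbonyl oxygen of 5 only); trimethyl orthoformate, COC(OC)OC (the two methoxy groups of 6)
Why: Ozonolysis cleaves the only C=C bond and the hindered, non-enolisable aldehyde is acetalised under acid catalysis without touching C3 or C4.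

Step 3
Reactants: 6 (5R)-5-[(2R)-1-hydroxy-3,3-dimethoxy-2-methylpropan-2-yl]oxolan-2-one
Product: 7 (4R,5R)-4-hydroxy-5-(hydroxymethyl)-N,6,6-trimethoxy-N,5-dimethylhexanamide
Conditions: MeNHOMe·HCl, i-PrMgCl, THF, −20 to 0 °C
Reagents that add atoms: N,O-dimethylhydroxylamine hydrochloride, CNOC.Cl
Why: Aminolysis of the γ-lactone by the chloromagnesium amide gives the N-methoxy-N-methyl amide, which frees the C3 hydroxyl and makes C10 an acyl donor that resists over-addition.

Step 4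
Reactants: 7 (4R,5R)-4-hydroxy-5-(hydroxymethyl)-N,6,6-trimethoxy-N,5-dimethylhexanamide
Product: 8 (4R,5R)-N,6,6-trimethoxy-N,5-dimethyl-4-[(triethylsilyl)oxy]-5-{[(triethylsilyl)oxy]methyl}hexanamide
Conditions: Et3SiCl, imidazole, DMAP (cat.), CH2Cl2, 0 °C to rt
Reagents that add atoms: chlorotriethylsilane, CC[Si](Cl)(CC)CC
Why: Standard silylation of both hydroxyls; the primary (C5–O) and secondary (C3–O) triethylsilyl ethers are told apart later under Swern conditions.

Step 5
Reactants: 8 (4R,5R)-N,6,6-trimethoxy-N,5-dimethyl-4-[(triethylsilyl)oxy]-5-{[(triethylsilyl)oxy]methyl}hexanamide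
Product: 9 ethyl (6R,7R)-8,8-dimethoxy-7-methyl-3-oxo-6-[(triethylsilyl)oxy]-7-{[(triethylsilyl)oxy]methyl}octanoate
Conditions: EtOAc, LiN(i-Pr)2, THF, −78 °C; then 8, −78 to −20 °C; aq. NH4Cl
Reagents that add atoms: ethyl acetate, CCOC(C)=O
Why: Claisen-type acylation of the lithium ester enolate by the N-methoxy-N-methyl amide, whose chelated tetrahedral adduct collapses to the β-keto ester only on work-up.

Step 6
Reactants: 9 ethyl (6R,7R)-8,8-dimethoxy-7-methyl-3-oxo-6-[(triethylsilyl)oxy]-7-{[(triethylsilyl)oxy]methyl}octanoate; 10 (4-bromobut-1-yn-1-yl)trimethylsilane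
Product: 11 ethyl (6R,7R)-8,8-dimethoxy-7-methyl-3-oxo-6-[(triethylsilyl)oxy]-7-{[(triethylsilyl)oxy]methyl}-2-[4-(trimethylsilyl)but-3-yn-1-yl]octanoate (C2 epimers)
Conditions: K2CO3, NaI (cat.), acetone, reflux
Reagents that add atoms: none
Why: C-alkylation (SN2) of the stabilised β-keto ester enolate with the primary homopropargylic halide installs C11–C14; the new centre at C9 forms as a mixture that is erased in step 7.

Step 7
Reactants: 11 ethyl (6R,7R)-8,8-dimethoxy-7-methyl-3-oxo-6-[(triethylsilyl)oxy]-7-{[(triethylsilyl)oxy]methyl}-2-[4-(trimethylsilyl)but-3-yn-1-yl]octanoate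
Product: 13 ethyl (2Z,6R,7R)-8,8-dimethoxy-7-methyl-6-[(triethylsilyl)oxy]-7-{[(triethylsilyl)oxy]methyl}-3-{[(trifluoromethyl)sulfonyl]oxy}-2-[4-(trimethylsilyl)but-3-yn-1-yl]oct-2-enoate, via sodium enolate 12 (not isolated)
Conditions: NaH, THF, 0 °C; then PhNTf2, 0 °C to rt
Reagents that add atoms: N-phenylbis(trifluoromethanesulfonimide), O=S(=O)(N(c1ccccc1)S(=O)(=O)C(F)(F)F)C(F)(F)F
Why: O-triflation of the sodium-chelated (Z)-enolate of the β-keto ester should give the (Z)-enol triflate (triflate cis to the ester), which fixes the C9=C10 geometry.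

Step 8
Reactants: 13 ethyl (2Z,6R,7R)-8,8-dimethoxy-7-methyl-6-[(triethylsilyl)oxy]-7-{[(triethylsilyl)oxy]methyl}-3-{[(trifluoromethyl)sulfonyl]oxy}-2-[4-(trimethylsilyl)but-3-yn-1-yl]oct-2-enoate
Product: 14 ethyl (2E,6R,7R)-8,8-dimethoxy-3,7-dimethyl-6-[(triethylsilyl)oxy]-7-{[(triethylsilyl)oxy]methyl}-2-[4-(trimethylsilyl)but-3-yn-1-yl]oct-2-enoate
Conditions: MeMgBr, Fe(acac)3 (5 mol%), THF/NMP, −30 °C
Reagents that add atoms: methylmagnesium bromide, C[Mg]Br
Why: Iron-catalysed cross-coupling of the enol triflate with the methyl Grignard reagent proceeds with retention of alkene geometry and faster than attack on the ester, so that C20 ends up cis to C8.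

Step 9
Reactants: 14 ethyl (2E,6R,7R)-8,8-dimethoxy-3,7-dimethyl-6-[(triethylsilyl)oxy]-7-{[(triethylsilyl)oxy]methyl}-2-[4-(trimethylsilyl)but-3-yn-1-yl]oct-2-enoate
Product: 16 (3E,7R,8R)-9,9-dimethoxy-2,4,8-trimethyl-7-[(triethylsilyl)oxy]-8-{[(triethylsilyl)oxy]methyl}-3-[4-(trimethylsilyl)but-3-yn-1-yl]non-3-en-2-ol, via methyl ketone 15 (not isolated)
Conditions: MeLi (4 equiv), CeCl3, THF, −78 to 0 °C
Reagents that add atoms: methyllithium, [Li]C
Why: Double 1,2-addition of the weakly basic organocerium reagent to the hindered ester should give the tertiary alcohol without γ-deprotonation, so the alkene geometry is kept.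

Step 10
Reactants: 16 (3E,7R,8R)-9,9-dimethoxy-2,4,8-trimethyl-7-[(triethylsilyl)oxy]-8-{[(triethylsilyl)oxy]methyl}-3-[4-(trimethylsilyl)but-3-yn-1-yl]non-3-en-2-ol
Product: 17 (3E,7R,8R)-9,9-dimethoxy-2,4,8-trimethyl-7-[(triethylsilyl)oxy]-8-{[(triethylsilyl)oxy]methyl}-3-[4-(trimethylsilyl)but-3-yn-1-yl]nona-1,3-diene
Conditions: Burgess reagent (Et3N+SO2N−CO2Me), PhMe, 50 °C
Reagents that add atoms: none
Why: syn-Elimination through the sulfamate ester can only take a hydrogen from one of the two methyl groups (C9 carries none), which gives the isopropenyl group and thus the 1,3-diene with unchanged C9=C10 geometry.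

Step 11
Reactants: 17 (3E,7R,8R)-9,9-dimethoxy-2,4,8-trimethyl-7-[(triethylsilyl)oxy]-8-{[(triethylsilyl)oxy]methyl}-3-[4-(trimethylsilyl)but-3-yn-1-yl]nona-1,3-diene
Product: 18 (2S,3R,6E)-2-(dimethoxymethyl)-2,6,8-trimethyl-3-[(triethylsilyl)oxy]-7-[4-(trimethylsilyl)but-3-yn-1-yl]nona-6,8-dienal
Conditions: (COCl)2, DMSO, CH2Cl2, −78 to −40 °C; then Et3N, −78 °C to rt
Reagents that add atoms: none
Why: Under Swern conditions a primary triethylsilyl ether is cleaved by the chlorosulfonium salt and oxidised to the aldehyde, while the secondary silyl ether, the acetal and the diene are left alone.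

Step 12
Reactants: 18 (2S,3R,6E)-2-(dimethoxymethyl)-2,6,8-trimethyl-3-[(triethylsilyl)oxy]-7-[4-(trimethylsilyl)but-3-yn-1-yl]nona-6,8-dienal
Product: 21 (1E,3R,4R,7E)-3-(dimethoxymethyl)-3,7,9-trimethyl-1-nitro-4-[(triethylsilyl)oxy]-8-[4-(trimethylsilyl)but-3-yn-1-yl]deca-1,7,9-triene, via nitro-aldol adduct 19 (not isolated), via mesylate 20 (not isolated)
Conditions: MeNO2, 1,1,3,3-tetramethylguanidine (10 mol%), THF, rt; then MsCl, Et3N, CH2Cl2, 0 °C
Reagents that add atoms: nitromethane, C[N+](=O)[O-]; methanesulfonyl chloride, CS(=O)(=O)Cl (mesyl group of 20 only)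
Why: Henry addition to the non-enolisable aldehyde followed by mesylation and E1cB elimination should give the thermodynamically preferred (E)-nitroalkene.

Step 13
Reactants: 21 (1E,3R,4R,7E)-3-(dimethoxymethyl)-3,7,9-trimethyl-1-nitro-4-[(triethylsilyl)oxy]-8-[4-(trimethylsilyl)but-3-yn-1-yl]deca-1,7,9-triene
Product: 23 (2R,3R,6E)-2,6,8-trimethyl-2-[(E)-2-nitroethenyl]-3-[(triethylsilyl)oxy]-7-[4-(trimethylsilyl)but-3-yn-1-yl]nona-6,8-dienal, via collidinium salt 22 (not isolated)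
Conditions: Et3SiOTf, 2,4,6-collidine, CH2Cl2, 0 °C; then H2O
Reagents that add atoms: water, O
Why: Silyl triflate and collidine convert the dimethyl acetal into a pyridinium-type N,O-acetal that water hydrolyses to the aldehyde under non-acidic conditions, which spares the acid-sensitive diene, the silyl ether and the nitroalkene.

Step 14
Reactants: 23 (2R,3R,6E)-2,6,8-trimethyl-2-[(E)-2-nitroethenyl]-3-[(triethylsilyl)oxy]-7-[4-(trimethylsilyl)but-3-yn-1-yl]nona-6,8-dienal
Product: 24 6α-nitro-3α-[(triethylsilyl)oxy]-14-(trimethylsilyl)-15,16-dinorlabd-8-en-13-yn-19-al (trans-fused, 5α-H, 10β-CH3)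
Conditions: PhMe (0.01 M), BHT (5 mol%), 110 °C
Reagents that add atoms: none
Why: Thermal type 1 intramolecular Diels–Alder reaction of normal electron demand: the nitro-activated C5=C6 dienophile adds suprafacially to C10 and C7 of the s-cis diene in one concerted, asynchronous [4+2] event, which forms C5–C10 and C6–C7 and leaves the tetrasubstituted C8=C9 bond in place. The closest known reaction type is the intramolecular nitroalkene Diels–Alder reaction of (E)-1-nitrodeca-1,7,9-trienes, which gives trans-fused decalins through the endo-nitro transition state. Ring B is closed by the [4+2] cycloaddition itself (all six ring atoms come from diene and dienophile) and ring A as the six-membered chair-like tether ring of the fused mode (C1–C4 between C10 and C5). C10 (β-methyl) is fixed by the (E) geometry of C9=C10 (methyl inside, tether outside), C5 (α-H, trans fusion) by the anti orientation of the tether with the nitro group endo, and C6 (α-nitro) by the (E) geometry of the dienophile. The diene face is chosen by C4 and C3: the small C19 formyl group and the C3 silyloxy group take the axial sites of the forming chair and the C4 methyl the equatorial one, which avoids a methyl/methyl 1,3-diaxial contact with the inside methyl on C10. The step needs chemoselectivity for the nitroalkene over the aldehyde and the silylalkyne and a rate above that of 1,5-hydrogen shift in the diene, which the strong activation by the nitro group and the short four-atom tether should secure.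

Step 15
Reactants: 24 6α-nitro-3α-[(triethylsilyl)oxy]-14-(trimethylsilyl)-15,16-dinorlabd-8-en-13-yn-19-al
Product: 26 6-oxo-3α-[(triethylsilyl)oxy]-14-(trimethylsilyl)-15,16-dinorlabd-8-en-13-yn-19-al, via potassium nitronate 25 (not isolated)
Conditions: KOt-Bu (1.05 equiv), THF, −40 °C; then aq. TiCl3, NH4OAc (pH 5–6), THF, 0 °C to rt
Reagents that add atoms: water, O
Why: Nef reaction in its reductive form: trivalent titanium reduces the nitronate to the imine, which is hydrolysed in the buffered medium, so that the β,γ-unsaturated ketone is not exposed to base and C5 (trans fusion) is not touched.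

Step 16
Reactants: 26 6-oxo-3α-[(triethylsilyl)oxy]-14-(trimethylsilyl)-15,16-dinorlabd-8-en-13-yn-19-al
Product: 28 3α-[(triethylsilyl)oxy]-15,16-dinorlabd-8-en-13-yne-6β,19-diol, via silylalkyne diol 27 (not isolated)
Conditions: NaBH4, MeOH, 0 °C; then K2CO3, rt
Reagents that add atoms: none
Why: Hydride should add to the C6 ketone from the α face because the β face is shielded by the axial C20 methyl and the axial C19 group, which sets 6β-OH; the aldehyde is reduced to C19–OH and methanolysis then frees the terminal alkyne.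

Step 17
Reactants: 28 3α-[(triethylsilyl)oxy]-15,16-dinorlabd-8-en-13-yne-6β,19-diol
Product: 30 methyl 6β,19-dihydroxy-3α-[(triethylsilyl)oxy]labda-8,13E-dien-15-oate, via alkenylalane 29 (not isolated)
Conditions: Me3Al (6 equiv), Cp2ZrCl2 (1 equiv), CH2Cl2, 0 °C to rt; then ClCO2Me, 0 °C to rt; aq. HCl
Reagents that add atoms: trimethylaluminium, C[Al](C)C; methyl chloroformate, COC(=O)Cl
Why: Zirconium-catalysed methylalumination of the terminal alkyne is a syn addition with methyl at the internal carbon, and acylation of the alkenylalane with retention should give the (13E)-enoate; the two hydroxyls are carried as aluminium alkoxides.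

Step 18
Reactants: 30 methyl 6β,19-dihydroxy-3α-[(triethylsilyl)oxy]labda-8,13E-dien-15-oate
Product: 32 3α,6β,19-trihydroxylabda-8,13E-dien-15-oic acid (CNP0246116.2), via lithium carboxylate 31 (not isolated)
Conditions: LiOH, THF/MeOH/H2O, rt; then 1 M HCl to pH 1, rt
Reagents that add atoms: lithium hydroxide, [Li+].[OH-]
Why: Saponification of the methyl ester followed by acid cleavage of the secondary triethylsilyl ether during acidification should give the target; no stereocentre is affected.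

**Compound list**

1 | methyl 4-oxobutanoate | COC(=O)CCC=O | starting material
2 | isoprene monoxide (2-methyl-2-vinyloxirane, racemic) | CC1(C=C)CO1 | starting material
3 | methyl (4R,5R)-4-hydroxy-5-(hydroxymethyl)-5-methylhept-6-enoate | COC(=O)CC[C@@H](O)[C@](C)(C=C)CO | intermediate (not isolated)
4 | (5R)-5-[(2R)-1-hydroxy-2-methylbut-3-en-2-yl]oxolan-2-one | O=C1CC[C@@H](O1)[C@](C)(C=C)CO | intermediate
5 | (2R)-3-hydroxy-2-methyl-2-[(2R)-5-oxooxolan-2-yl]propanal | O=C1CC[C@@H](O1)[C@](C)(C=O)CO | intermediate (not isolated)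
6 | (5R)-5-[(2R)-1-hydroxy-3,3-dimethoxy-2-methylpropan-2-yl]oxolan-2-one | O=C1CC[C@@H](O1)[C@](C)(C(OC)OC)CO | intermediate
7 | (4R,5R)-4-hydroxy-5-(hydroxymethyl)-N,6,6-trimethoxy-N,5-dimethylhexanamide | CON(C)C(=O)CC[C@@H](O)[C@](C)(C(OC)OC)CO | intermediate
8 | (4R,5R)-N,6,6-trimethoxy-N,5-dimethyl-4-[(triethylsilyl)oxy]-5-{[(triethylsilyl)oxy]methyl}hexanamide | CON(C)C(=O)CC[C@@H](O[Si](CC)(CC)CC)[C@](C)(C(OC)OC)CO[Si](CC)(CC)CC | intermediate
9 | ethyl (6R,7R)-8,8-dimethoxy-7-methyl-3-oxo-6-[(triethylsilyl)oxy]-7-{[(triethylsilyl)oxy]methyl}octanoate | CCOC(=O)CC(=O)CC[C@@H](O[Si](CC)(CC)CC)[C@](C)(C(OC)OC)CO[Si](CC)(CC)CC | intermediate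
10 | (4-bromobut-1-yn-1-yl)trimethylsilane | C[Si](C)(C)C#CCCBr | starting material
11 | ethyl (6R,7R)-8,8-dimethoxy-7-methyl-3-oxo-6-[(triethylsilyl)oxy]-7-{[(triethylsilyl)oxy]methyl}-2-[4-(trimethylsilyl)but-3-yn-1-yl]octanoate (C2 epimers) | CCOC(=O)C(CCC#C[Si](C)(C)C)C(=O)CC[C@@H](O[Si](CC)(CC)CC)[C@](C)(C(OC)OC)CO[Si](CC)(CC)CC | intermediate
12 | sodium (Z)-enolate of 11 | CCOC(=O)/C(CCC#C[Si](C)(C)C)=C(\[O-])CC[C@@H](O[Si](CC)(CC)CC)[C@](C)(C(OC)OC)CO[Si](CC)(CC)CC.[Na+] | intermediate (not isolated)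
13 | ethyl (2Z,6R,7R)-8,8-dimethoxy-7-methyl-6-[(triethylsilyl)oxy]-7-{[(triethylsilyl)oxy]methyl}-3-{[(trifluoromethyl)sulfonyl]oxy}-2-[4-(trimethylsilyl)but-3-yn-1-yl]oct-2-enoate | CCOC(=O)/C(CCC#C[Si](C)(C)C)=C(\OS(=O)(=O)C(F)(F)F)CC[C@@H](O[Si](CC)(CC)CC)[C@](C)(C(OC)OC)CO[Si](CC)(CC)CC | intermediate
14 | ethyl (2E,6R,7R)-8,8-dimethoxy-3,7-dimethyl-6-[(triethylsilyl)oxy]-7-{[(triethylsilyl)oxy]methyl}-2-[4-(trimethylsilyl)but-3-yn-1-yl]oct-2-enoate | CCOC(=O)/C(CCC#C[Si](C)(C)C)=C(\C)CC[C@@H](O[Si](CC)(CC)CC)[C@](C)(C(OC)OC)CO[Si](CC)(CC)CC | intermediate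
15 | (3E,7R,8R)-9,9-dimethoxy-4,8-dimethyl-7-[(triethylsilyl)oxy]-8-{[(triethylsilyl)oxy]methyl}-3-[4-(trimethylsilyl)but-3-yn-1-yl]non-3-en-2-one | CC(=O)/C(CCC#C[Si](C)(C)C)=C(\C)CC[C@@H](O[Si](CC)(CC)CC)[C@](C)(C(OC)OC)CO[Si](CC)(CC)CC | intermediate (not isolated)
16 | (3E,7R,8R)-9,9-dimethoxy-2,4,8-trimethyl-7-[(triethylsilyl)oxy]-8-{[(triethylsilyl)oxy]methyl}-3-[4-(trimethylsilyl)but-3-yn-1-yl]non-3-en-2-ol | CC(C)(O)/C(CCC#C[Si](C)(C)C)=C(\C)CC[C@@H](O[Si](CC)(CC)CC)[C@](C)(C(OC)OC)CO[Si](CC)(CC)CC | intermediate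
17 | (3E,7R,8R)-9,9-dimethoxy-2,4,8-trimethyl-7-[(triethylsilyl)oxy]-8-{[(triethylsilyl)oxy]methyl}-3-[4-(trimethylsilyl)but-3-yn-1-yl]nona-1,3-diene | C=C(C)/C(CCC#C[Si](C)(C)C)=C(\C)CC[C@@H](O[Si](CC)(CC)CC)[C@](C)(C(OC)OC)CO[Si](CC)(CC)CC | intermediate
18 | (2S,3R,6E)-2-(dimethoxymethyl)-2,6,8-trimethyl-3-[(triethylsilyl)oxy]-7-[4-(trimethylsilyl)but-3-yn-1-yl]nona-6,8-dienal | C=C(C)/C(CCC#C[Si](C)(C)C)=C(\C)CC[C@@H](O[Si](CC)(CC)CC)[C@](C)(C(OC)OC)C=O | intermediate
19 | (3R,4R,7E)-3-(dimethoxymethyl)-3,7,9-trimethyl-1-nitro-4-[(triethylsilyl)oxy]-8-[4-(trimethylsilyl)but-3-yn-1-yl]deca-7,9-dien-2-ol (C2 epimers) | C=C(C)/C(CCC#C[Si](C)(C)C)=C(\C)CC[C@@H](O[Si](CC)(CC)CC)[C@](C)(C(OC)OC)C(O)C[N+](=O)[O-] | intermediate (not isolated)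
20 | (3S,4R,7E)-3-(dimethoxymethyl)-3,7,9-trimethyl-1-nitro-4-[(triethylsilyl)oxy]-8-[4-(trimethylsilyl)but-3-yn-1-yl]deca-7,9-dien-2-yl methanesulfonate (C2 epimers) | C=C(C)/C(CCC#C[Si](C)(C)C)=C(\C)CC[C@@H](O[Si](CC)(CC)CC)[C@](C)(C(OC)OC)C(OS(C)(=O)=O)C[N+](=O)[O-] | intermediate (not isolated)
21 | (1E,3R,4R,7E)-3-(dimethoxymethyl)-3,7,9-trimethyl-1-nitro-4-[(triethylsilyl)oxy]-8-[4-(trimethylsilyl)but-3-yn-1-yl]deca-1,7,9-triene | C=C(C)/C(CCC#C[Si](C)(C)C)=C(\C)CC[C@@H](O[Si](CC)(CC)CC)[C@](C)(C(OC)OC)/C=C/[N+](=O)[O-] | intermediate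
22 | 1-[(2R,3R,6E)-1-methoxy-2,6,8-trimethyl-2-[(E)-2-nitroethenyl]-3-[(triethylsilyl)oxy]-7-[4-(trimethylsilyl)but-3-yn-1-yl]nona-6,8-dien-1-yl]-2,4,6-trimethylpyridin-1-ium trifluoromethanesulfonate (C1 epimers) | C=C(C)/C(CCC#C[Si](C)(C)C)=C(\C)CC[C@@H](O[Si](CC)(CC)CC)[C@](C)(C(OC)[n+]1c(C)cc(C)cc1C)/C=C/[N+](=O)[O-].[O-]S(=O)(=O)C(F)(F)F | intermediate (not isolated)
23 | (2R,3R,6E)-2,6,8-trimethyl-2-[(E)-2-nitroethenyl]-3-[(triethylsilyl)oxy]-7-[4-(trimethylsilyl)but-3-yn-1-yl]nona-6,8-dienal | C=C(C)/C(CCC#C[Si](C)(C)C)=C(\C)CC[C@@H](O[Si](CC)(CC)CC)[C@](C)(C=O)/C=C/[N+](=O)[O-] | intermediate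
24 | 6α-nitro-3α-[(triethylsilyl)oxy]-14-(trimethylsilyl)-15,16-dinorlabd-8-en-13-yn-19-al | CC1=C(CCC#C[Si](C)(C)C)[C@@]2(C)CC[C@@H](O[Si](CC)(CC)CC)[C@](C)(C=O)[C@@H]2[C@@H]([N+](=O)[O-])C1 | intermediate
25 | potassium nitronate of 24 (C6 aci-nitro salt) | CC1=C(CCC#C[Si](C)(C)C)[C@@]2(C)CC[C@@H](O[Si](CC)(CC)CC)[C@](C)(C=O)[C@@H]2C(=[N+]([O-])[O-])C1.[K+] | intermediate (not isolated)
26 | 6-oxo-3α-[(triethylsilyl)oxy]-14-(trimethylsilyl)-15,16-dinorlabd-8-en-13-yn-19-al | CC1=C(CCC#C[Si](C)(C)C)[C@@]2(C)CC[C@@H](O[Si](CC)(CC)CC)[C@](C)(C=O)[C@@H]2C(=O)C1 | intermediate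
27 | 3α-[(triethylsilyl)oxy]-14-(trimethylsilyl)-15,16-dinorlabd-8-en-13-yne-6β,19-diol | CC1=C(CCC#C[Si](C)(C)C)[C@@]2(C)CC[C@@H](O[Si](CC)(CC)CC)[C@](C)(CO)[C@@H]2[C@H](O)C1 | intermediate (not isolated)
28 | 3α-[(triethylsilyl)oxy]-15,16-dinorlabd-8-en-13-yne-6β,19-diol | CC1=C(CCC#C)[C@@]2(C)CC[C@@H](O[Si](CC)(CC)CC)[C@](C)(CO)[C@@H]2[C@H](O)C1 | intermediate
29 | (13E)-14-(dimethylalumanyl)-3α-[(triethylsilyl)oxy]-15-norlabda-8,13-diene-6β,19-diol as its 6,19-bis(dimethylaluminium) alkoxide | CC1=C(CC/C(C)=C/[Al](C)C)[C@@]2(C)CC[C@@H](O[Si](CC)(CC)CC)[C@](C)(CO[Al](C)C)[C@@H]2[C@H](O[Al](C)C)C1 | intermediate (not isolated)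
30 | methyl 6β,19-dihydroxy-3α-[(triethylsilyl)oxy]labda-8,13E-dien-15-oate | CC1=C(CC/C(C)=C/C(=O)OC)[C@@]2(C)CC[C@@H](O[Si](CC)(CC)CC)[C@](C)(CO)[C@@H]2[C@H](O)C1 | intermediate
31 | lithium 6β,19-dihydroxy-3α-[(triethylsilyl)oxy]labda-8,13E-dien-15-oate | CC1=C(CC/C(C)=C/C(=O)[O-])[C@@]2(C)CC[C@@H](O[Si](CC)(CC)CC)[C@](C)(CO)[C@@H]2[C@H](O)C1.[Li+] | intermediate (not isolated)
32 | 3α,6β,19-trihydroxylabda-8,13E-dien-15-oic acid (CNP0246116.2) | CC1=C(CC/C(C)=C/C(=O)O)[C@@]2(C)CC[C@@H](O)[C@](C)(CO)[C@@H]2[C@H](O)C1 | target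

**Step count and risks**

Total steps: 18. Longest linear sequence: 18 steps (from 1 to 32; 2 and 10 are bought).

Steps most likely to fail:

Step 14 (key cycloaddition). The cycloaddition may be too slow at the crowded C5–C10 bond, so that polymerisation or hetero-cycloaddition of the nitroalkene, or loss of endo and facial selectivity at a higher temperature, takes over. The fallback changes the dienophile to a thermally robust alkenylboronate whose C–B bond is oxidised afterwards. It sets out from aldehyde 18, which with lithiated CH2(Bpin)2 (made with lithium 2,2,6,6-tetramethylpiperidide) should give in a boron–Wittig reaction the (E)-alkenylboronate acetal F1. Acetal cleavage as in step 13 gives the alkenylboronate aldehyde F2, which tolerates heating to 150–170 °C and should cyclise in the same sense to the 6α-boryl cycloadduct F3. Oxidation with NaBO3 gives with retention the 6α-hydroxy aldehyde F4, and Dess–Martin periodinane brings the route back at keto aldehyde 26; steps 12 to 15 are bypassed.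

Step 15 (Nef reaction). At the nitronate stage the base may attack the neighbouring aldehyde, or move the C8=C9 bond into conjugation once the ketone appears. The fallback avoids the nitronate: it sets out from 24, whose secondary nitro group is reduced under near-neutral conditions with SnCl2, PhSH and Et3N to the oxime F5, and reductive deoximation with buffered aqueous TiCl3 comes back at 26.

Step 17 (methylalumination–acylation). Aggregation of the aluminium alkoxides may stall the carbometalation, or the alkenylalane may be protonated before it is acylated. The fallback builds the enoate by olefination: it sets out from alkyne 28, which on gold-catalysed hydration (Ph3PAuNTf2, MeOH/H2O) should give the methyl ketone F6, and a Horner–Wadsworth–Emmons reaction with trimethyl phosphonoacetate and NaH comes back at ester 30. The (13E) isomer should dominate and the (13Z) isomer has to be removed.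

Further compounds

F1 | step 14 | 2-[(1E,3R,4R,7E)-3-(dimethoxymethyl)-3,7,9-trimethyl-4-[(triethylsilyl)oxy]-8-[4-(trimethylsilyl)but-3-yn-1-yl]deca-1,7,9-trien-1-yl]-4,4,5,5-tetramethyl-1,3,2-dioxaborolane | C=C(C)/C(CCC#C[Si](C)(C)C)=C(\C)CC[C@@H](O[Si](CC)(CC)CC)[C@](C)(C(OC)OC)/C=C/B1OC(C)(C)C(C)(C)O1
F2 | step 14 | (2R,3R,6E)-2,6,8-trimethyl-2-[(E)-2-(4,4,5,5-tetramethyl-1,3,2-dioxaborolan-2-yl)ethenyl]-3-[(triethylsilyl)oxy]-7-[4-(trimethylsilyl)but-3-yn-1-yl]nona-6,8-dienal | C=C(C)/C(CCC#C[Si](C)(C)C)=C(\C)CC[C@@H](O[Si](CC)(CC)CC)[C@](C)(C=O)/C=C/B1OC(C)(C)C(C)(C)O1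
F3 | step 14 | 6α-(4,4,5,5-tetramethyl-1,3,2-dioxaborolan-2-yl)-3α-[(triethylsilyl)oxy]-14-(trimethylsilyl)-15,16-dinorlabd-8-en-13-yn-19-al | CC1=C(CCC#C[Si](C)(C)C)[C@@]2(C)CC[C@@H](O[Si](CC)(CC)CC)[C@](C)(C=O)[C@@H]2[C@@H](B3OC(C)(C)C(C)(C)O3)C1
F4 | step 14 | 6α-hydroxy-3α-[(triethylsilyl)oxy]-14-(trimethylsilyl)-15,16-dinorlabd-8-en-13-yn-19-al | CC1=C(CCC#C[Si](C)(C)C)[C@@]2(C)CC[C@@H](O[Si](CC)(CC)CC)[C@](C)(C=O)[C@@H]2[C@@H](O)C1
F5 | step 15 | 6-(hydroxyimino)-3α-[(triethylsilyl)oxy]-14-(trimethylsilyl)-15,16-dinorlabd-8-en-13-yn-19-al | CC1=C(CCC#C[Si](C)(C)C)[C@@]2(C)CC[C@@H](O[Si](CC)(CC)CC)[C@](C)(C=O)[C@@H]2C(=NO)C1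
F6 | step 17 | 6β,19-dihydroxy-3α-[(triethylsilyl)oxy]-14,15-dinorlabd-8-en-13-one | CC1=C(CCC(C)=O)[C@@]2(C)CC[C@@H](O[Si](CC)(CC)CC)[C@](C)(CO)[C@@H]2[C@H](O)C1
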